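## The problem

Quercetin 3,3'-bissulfate is a flat, achiral flavonol in which ring A (a phloroglucinol unit) is fused to the γ-pyrone ring C and ring B (a catechol) is bonded to C2. There is no stereocentre to set or to use for control, so the difficulty is regiochemical: of five similar oxygens, O3 and O3' must carry sulfate while O5, O7 and O4' end as free hydroxyls. O3' and O4' are neighbours on ring B and cannot be told apart reliably once both are phenols, so they have to enter the molecule already different. The sulfate monoesters are ionic and acid-labile, so sulfation has to come next to last and the final deprotection has to be neutral (hydrogenolysis of benzyl ethers). Other fragile features are the free 3-hydroxyflavone and catechol stage (air oxidation under base) and the 5-O-benzyl ether (chelation-assisted cleavage by strong acid). The feature that permits a non-classical entry is that C1', C6', C5' and C4' of ring B, with O4' on the last carbon, correspond to C6, C5, C4 and C3 of a 3-oxygenated 2-pyrone bonded to C2 of ring C through its C6. The two missing carbons, C2' and C3' with O3', are the two carbons of an ynol ether, so O4' can come from the pyrone and O3' from the alkyne. The price is that the 2-pyrone is opened by hydroxide and amines and the silyl ynol ether is destroyed by acid, which limits what may be done before and during the key step.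

## Retrosynthesis

**Sulfate and benzyl groups (26 ⇒ 24 ⇒ 23).** The two S–O bonds and the three benzyl C–O bonds are cut first. Sulfating after debenzylation would be unselective, so the sulfates go onto diol 23, in which O5, O7 and O4' are benzylated, and the salt 24 is debenzylated by hydrogenolysis. Compound 23 is a neutral, chromatographable tri-O-benzylquercetin. The forward steps must sulfate both the enolic O3 and the phenolic O3' and then keep the pH near neutral.

**Twin silyl ethers (23 ⇒ 22).** O3 and O3' are masked by the same triisopropylsilyl group, so one buffered fluoride treatment frees exactly the two oxygens that are to be sulfated. An acetal on O3 was rejected: it would need its own acidic removal and would not survive the acid that closes ring C. A silyl ether on O3 also survives that closure and, as a donor, lowers the acceptor character of the chromone C2=C3 bond in the key step.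

**Ring B (22 ⇒ 16 + 20).** The bonds C1'–C2' and C3'–C4' are cut, and the lactone bridge that leaves as CO2 in the forward direction is restored across C1' and C4'. This returns the 6-(chromon-2-yl)-3-(benzyloxy)-2-pyrone 16 and (triisopropylsilyloxy)ethyne 20. The neighbouring cuts (C2–C1' by cross-coupling, or ring B bought as a benzoic acid) depend on a catechol that has already been differentiated by selective alkylation. Here the benzyl ether on O4' comes from the pyrone and the silyl ether on O3' from the alkyne, so the two oxygens differ by origin. The forward reaction must be regioselective (alkyne CH to pyrone C6) and must run without acid or base.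

**The ynol ether (20 ⇒ 17).** The O–Si bond and the C–O bond of 20 are cut back to acetylene 17, an oxygen-atom donor and a bulky silyl triflate. The compound is not assumed to be purchasable. The forward step must hold the monolithium acetylide cold and silylate the ynolate on oxygen.

**Ring C (16 ⇒ 15 ⇒ 13 + 7, through 14).** The O1–C2 bond is cut (cyclodehydration), then the C3–C(acyl) bond of the 1,3-diketone 15. This gives the ω-silyloxy-2-hydroxyacetophenone 13 and the pyrone acid 7, used as its chloride 14. Two alternatives were rejected because of the pyrone: a chalcone oxidised with alkaline peroxide would open it, and oxidation at C3 after ring closure would attack its enol ether. O3 is therefore carried in on the ketone. The acylation must find the acid chloride and leave the pyrone alone.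

**The ketone (13 ⇒ 12 ⇒ 9 ⇒ 8).** The ω-oxygen is introduced by Rubottom oxidation of the doubly benzylated acetophenone 9, itself made from the trihydroxy ketone 8 with two equivalents of benzyl bromide 5. α-Halogenation and displacement was rejected because the free ortho phenol would close to a benzofuranone. The primary hydroxyl of diol 12 is then silylated selectively; the chelated phenol is left free for ring closure.

**The pyrone acid (7 ⇒ 6 ⇒ 4 ⇒ 3 ⇒ 2 ⇒ 1).** All six carbons and the oxygen pattern of the pyrone come from galactaric acid 1 by dehydration. The acid is held as a tert-butyl ester while O3 is benzylated, because that ester is removed by acid; saponification of any other ester would endanger the pyrone ring.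

## Roads not taken

Alternative 1: Friedel–Crafts closure to a dihydroflavonol. The cut is C4–C4a at the chromanone oxidation level. In the forward step the hydroxy acid A1 is activated with trifluoroacetic anhydride and acylates its own 3,5-bis(benzyloxy)phenoxy ring to give the trans chromanone A2.
- Merits: the nucleophilic ring is symmetric, so no regiochemical question arises. Ring B enters with O3' (allyl) and O4' (benzyl) already different. Every step is classical.
- Weak points: the free hydroxyl of A1 is acylated by the anhydride. The benzylic aryloxy carbon β to the activated carboxyl can ionise or eliminate under acid. Two stereocentres are made only to be erased in a late dehydrogenation, which must spare the allyl ether and the electron-rich ring A.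
- Comparison: in keeping O3' and O4' apart this road is as secure as the chosen one, and its ring-forming step is more predictable. The chosen plan sets against it direct arrival at the flavonol oxidation level, no stereocentres, and no strongly acidic C–C bond formation next to a labile benzylic ether.

Alternative 2: thermal condensation of the triol with a keto ester. C4–C4a and O1–C2 are cut together. Phloroglucinol A3 and the α-silyloxy aroylacetate A4 are heated without solvent (Mentzer pyrone synthesis) to give A5.
- Merits: it is the shortest route on paper, and ring A needs no protection before the condensation.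
- Weak points: the melt temperature is far above what an α-silyloxy β-keto ester is likely to bear (silyl migration, elimination, decarboxylation). Coumarin formation competes. A5 has a free 7-OH that would take up sulfate, so it must be benzylated selectively next to two silyl ethers under base, where silyl migration on the catechol threatens the O3'/O4' assignment.
- Comparison: if the condensation worked, this road would be several steps shorter than the chosen one. The chosen plan offers mild conditions at every stage and a ring A that is protected correctly from the start.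

Alternative 3: carbonylative ketone arylation. C4a–C4 and C3–C4 are cut, C4 being delivered by carbonylation. The aryl iodide A6 and the enolate of ketone A7 are joined under Pd(dba)2 and Xantphos to the open-chain diketone A8; no ring closes.
- Merits: it is the most convergent assembly (three components, two bonds). O3 and O3' carry the same acetal and can be unmasked together, as the twin silyl ethers are in the chosen route.
- Weak points: A6 is doubly ortho-substituted and electron-rich, so oxidative addition and acyl transfer are slow and direct arylation without carbonylation competes. The enolate must react at an oxygenated carbon. Ring C can close only after one ortho benzyl ether of A8 is removed selectively.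
- Comparison: if one acidic operation achieved debenzylation, acetal loss and cyclisation, this road could reach a compound like 23 in fewer steps than the chosen plan. The chosen plan has a free phenol in place for ring closure (13) and a protecting-group logic that needs no selective debenzylation.

Key step: step 12

Assumption: the target is drawn as the free bis(hydrogen sulfate); the sulfate esters are carried as the dipotassium salt 24 and protonated only in the last operation, and the free acid is expected to need cold, dry storage.

Assumption: (triisopropylsilyloxy)ethyne 20 is not taken to be a stock chemical and is made in step 11; galactaric acid, 2,4,6-trihydroxyacetophenone, benzyl bromide and acetylene are bought.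

## Route

Step 1
Reactants: 1 galactaric acid
Product: 2 potassium 3-(acetyloxy)-2-oxo-2H-pyran-6-carboxylate
Conditions: Ac2O, KOAc, 100 °C; salt collected by filtration
Reagents that add atoms: acetic anhydride, CC(=O)OC(C)=O; potassium acetate, CC(=O)[O-].[K+]
Why: Known dehydrative conversion of aldaric acids into 3-acyloxy-2-pyrone-6-carboxylate salts: peracetylation, two β-eliminations of acetic acid and lactonisation give the pyrone, whose enol is trapped as the acetate; the four stereocentres of 1 are erased.

Step 2
Reactants: 2 potassium 3-(acetyloxy)-2-oxo-2H-pyran-6-carboxylate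
Product: 3 3-hydroxy-2-oxo-2H-pyran-6-carboxylic acid
Conditions: 6 M HCl, H2O, 25 → 50 °C
Reagents that add atoms: none
Why: Acid hydrolysis of the enol acetate and protonation of the carboxylate; the 2-pyrone tolerates aqueous acid, and the temperature stays well below that of decarboxylation.

Step 3
Reactants: 3 3-hydroxy-2-oxo-2H-pyran-6-carboxylic acid
Product: 4 tert-butyl 3-hydroxy-2-oxo-2H-pyran-6-carboxylate
Conditions: Cl3CC(=NH)Ot-Bu (2.5 equiv), THF/cyclohexane, 25 °C
Reagents that add atoms: tert-butyl 2,2,2-trichloroacetimidate, CC(C)(C)OC(=N)C(Cl)(Cl)Cl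
Why: Trichloroacetimidate esterification: the carboxylic acid protonates the imidate and captures the tert-butyl cation, while the much less acidic enolic hydroxyl does not react without an added Lewis acid.

Step 4
Reactants: 4 tert-butyl 3-hydroxy-2-oxo-2H-pyran-6-carboxylate; 5 benzyl bromide
Product: 6 tert-butyl 3-(benzyloxy)-2-oxo-2H-pyran-6-carboxylate
Conditions: BnBr (1.2 equiv), K2CO3, DMF, 25 °C
Reagents that add atoms: none
Why: Williamson ether synthesis on the acidic 3-hydroxypyrone, a known O-alkylation of 3-hydroxy-2-pyrone-6-carboxylic esters; carbonate is too weak a nucleophile to open the pyrone and the tert-butyl ester is inert.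

Step 5
Reactants: 6 tert-butyl 3-(benzyloxy)-2-oxo-2H-pyran-6-carboxylate
Product: 7 3-(benzyloxy)-2-oxo-2H-pyran-6-carboxylic acid
Conditions: CF3CO2H/CH2Cl2 (1:3), 25 °C
Reagents that add atoms: none
Why: Acidolysis of a tert-butyl ester (alkyl–oxygen cleavage, loss of isobutene); this frees the acid without hydroxide, which would open the pyrone, and the benzyl ether on the electron-poor pyrone is stable to the acid at room temperature.

Step 6
Reactants: 8 2,4,6-trihydroxyacetophenone; 5 benzyl bromide
Product: 9 1-[2,4-bis(benzyloxy)-6-hydroxyphenyl]ethan-1-one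
Conditions: BnBr (2.1 equiv in all), K2CO3, DMF, 25 °C
Reagents that add atoms: benzyl bromide, BrCc1ccccc1 (a second equivalent of 5; each of the two benzyl ethers of 9 takes one equivalent)
Why: Twofold Williamson ether synthesis with two equivalents of benzyl bromide; the para hydroxyl and one ortho hydroxyl are alkylated, and the second ortho hydroxyl is held back by its hydrogen bond to the ketone, a known selective bis-benzylation of this ketone.

Step 7
Reactants: 9 1-[2,4-bis(benzyloxy)-6-hydroxyphenyl]ethan-1-one
Product: 12 1-[2,4-bis(benzyloxy)-6-hydroxyphenyl]-2-hydroxyethan-1-one, via bis(trimethylsilyl) enol ether 10 (not isolated), via α-(trimethylsilyloxy) ketone 11 (not isolated)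
Conditions: Me3SiOTf (2.4 equiv), Et3N, CH2Cl2, 0 °C; mCPBA (1.05 equiv), NaHCO3, CH2Cl2, −20 → 0 °C; 1 M HCl, THF, 0 °C
Reagents that add atoms: mCPBA, OOC(=O)c1cccc(Cl)c1 (the ω-oxygen); trimethylsilyl triflate, C[Si](C)(C)OS(=O)(=O)C(F)(F)F (two equivalents silylate the phenol and the enolate; silicon held only in 10 and 11)
Why: Rubottom oxidation: the silyl enol ether is epoxidised much faster than the ring or the ketone is attacked, the silyloxy epoxide rearranges to the α-silyloxy ketone, and dilute acid removes both trimethylsilyl groups; no halide is involved, so the free ortho phenol cannot close to a benzofuranone.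

Step 8
Reactants: 12 1-[2,4-bis(benzyloxy)-6-hydroxyphenyl]-2-hydroxyethan-1-one
Product: 13 1-[2,4-bis(benzyloxy)-6-hydroxyphenyl]-2-[(triisopropylsilyl)oxy]ethan-1-one
Conditions: i-Pr3SiCl (1.1 equiv), imidazole, DMF, 0 → 25 °C
Reagents that add atoms: triisopropylsilyl chloride, CC(C)[Si](Cl)(C(C)C)C(C)C
Why: Imidazole-mediated silylation; the bulky silyl chloride takes the primary hydroxyl and leaves the hindered phenol that is hydrogen-bonded to the ketone.

Step 9
Reactants: 7 3-(benzyloxy)-2-oxo-2H-pyran-6-carboxylic acid; 13 1-[2,4-bis(benzyloxy)-6-hydroxyphenyl]-2-[(triisopropylsilyl)oxy]ethan-1-one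
Product: 15 1-[2,4-bis(benzyloxy)-6-hydroxyphenyl]-3-[3-(benzyloxy)-2-oxo-2H-pyran-6-yl]-2-[(triisopropylsilyl)oxy]propane-1,3-dione (racemic; enolisable), via acid chloride 14 (not isolated)
Conditions: 7, (COCl)2, DMF (cat.), CH2Cl2, 0 → 25 °C, evaporate; 13, LiN(SiMe3)2 (3.2 equiv), THF, −78 °C, then 14 (1.3 equiv), −78 → −20 °C; 1 M HCl, 0 °C
Reagents that add atoms: oxalyl chloride, O=C(Cl)C(=O)Cl (chlorine held only in 14; no reagent atom remains in 15)
Why: Acid chloride formation, then C-acylation of the phenoxide–enolate dianion of an o-hydroxyaryl ketone (one-flask form of the Baker–Venkataraman diketone synthesis; any O-acyl ester formed rearranges to the same diketone under the excess base). The acid chloride is by far the most electrophilic site at −78 °C, so the pyrone is spared; the new stereocentre is formed racemic and disappears in step 10.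

Step 10
Reactants: 15 1-[2,4-bis(benzyloxy)-6-hydroxyphenyl]-3-[3-(benzyloxy)-2-oxo-2H-pyran-6-yl]-2-[(triisopropylsilyl)oxy]propane-1,3-dione
Product: 16 5,7-bis(benzyloxy)-2-[3-(benzyloxy)-2-oxo-2H-pyran-6-yl]-3-[(triisopropylsilyl)oxy]-4H-chromen-4-one
Conditions: TsOH·H2O (0.2 equiv), PhMe, 4 Å MS, 80 °C
Reagents that add atoms: none
Why: Acid-catalysed cyclodehydration of an o-hydroxyaryl 1,3-diketone (second stage of the Baker–Venkataraman flavone synthesis): the phenol adds to the pyronyl ketone in a 6-exo-trig closure and water is lost. Catalytic anhydrous acid is chosen so that the silyl ether, which becomes a robust enol-type silyl ether once C2=C3 forms, and the 5-benzyl ether survive.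

Step 11
Reactants: 17 acetylene
Product: 20 (triisopropylsilyloxy)ethyne, via lithium acetylide 18 (not isolated), via lithium ethynolate 19 (not isolated)
Conditions: 17 (excess, satd. in THF), n-BuLi, −78 °C; t-BuOOLi (from t-BuOOH and LiN(SiMe3)2), THF, −78 → −20 °C; i-Pr3SiOTf, −78 → 0 °C; distilled and kept as a toluene solution
Reagents that add atoms: tert-butyl hydroperoxide, CC(C)(C)OO (the oxygen); triisopropylsilyl triflate, CC(C)[Si](OS(=O)(=O)C(F)(F)F)(C(C)C)C(C)C; n-butyllithium, [Li]CCCC (lithium held only in 18 and 19)
Why: Oxidation of a lithium acetylide by lithium tert-butyl peroxide to the lithium ynolate and O-silylation with a bulky silyl triflate, the standard route from terminal alkynes to 1-silyloxyalkynes, here applied to acetylene itself; excess acetylene and low temperature keep the monolithium acetylide, and the hard, bulky triflate favours silylation on oxygen.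

Step 12
Reactants: 16 5,7-bis(benzyloxy)-2-[3-(benzyloxy)-2-oxo-2H-pyran-6-yl]-3-[(triisopropylsilyl)oxy]-4H-chromen-4-one; 20 (triisopropylsilyloxy)ethyne
Product: 22 5,7-bis(benzyloxy)-2-{4-(benzyloxy)-3-[(triisopropylsilyl)oxy]phenyl}-3-[(triisopropylsilyl)oxy]-4H-chromen-4-one, via bridged lactone 21 (not isolated)
Conditions: 20 (3 equiv), PhMe (dry, degassed), 90 °C, sealed tube
Reagents that add atoms: none
Why: Inverse-electron-demand Diels–Alder reaction of a 2-pyrone with an ynol ether, followed by cycloreversion with loss of CO2; this is the established pyrone-to-arene benzannulation with electron-rich alkynes. The pyrone of 16 is the 4π component (C3=C4–C5=C6); its LUMO, polarised by the lactone carbonyl, has the larger terminal coefficient at C6, and the HOMO of 20 is largest at the unsubstituted carbon, so the concerted but asynchronous addition joins the alkyne CH to pyrone C6 (C1'–C2') and the silyloxy carbon to pyrone C3 (C3'–C4'). Ring B is thus closed by an intermolecular (4+2) cycloaddition, and the bridged lactone 21 then loses CO2 in a retro-(4+2) step driven by aromatisation. No stereocentre remains: the two bridgeheads of 21 are fixed by the bicycle and become sp2 carbons. The selectivity needed is regiochemical (silyloxy group next to the benzyloxy group, not next to ring C); it is secured by the electronic match above and by sterics, since the bulky silyloxy carbon avoids the pyrone terminus that carries the chromone and its O3 silyl ether. The donor silyloxy group at C3 of ring C also keeps the chromone C2=C3 bond from competing as an acceptor for the ynol ether. Neutral aprotic conditions protect the ynol ether and both silyl ethers.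

Step 13
Reactants: 22 5,7-bis(benzyloxy)-2-{4-(benzyloxy)-3-[(triisopropylsilyl)oxy]phenyl}-3-[(triisopropylsilyl)oxy]-4H-chromen-4-one
Product: 23 5,7-bis(benzyloxy)-2-[4-(benzyloxy)-3-hydroxyphenyl]-3-hydroxy-4H-chromen-4-one
Conditions: Bu4NF (2.5 equiv), AcOH (2.5 equiv), THF, 0 → 25 °C, under argon
Reagents that add atoms: none
Why: Fluoride cleavage of an aryl and an enol silyl ether (both good leaving groups on silicon); acetic acid buffers the phenoxides so that the free flavonol is not oxidised, and benzyl ethers are untouched.

Step 14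
Reactants: 23 5,7-bis(benzyloxy)-2-[4-(benzyloxy)-3-hydroxyphenyl]-3-hydroxy-4H-chromen-4-one
Product: 24 dipotassium 5,7-bis(benzyloxy)-2-[4-(benzyloxy)-3-(sulfonatooxy)phenyl]-4-oxo-4H-chromen-3-yl sulfate
Conditions: SO3·pyridine (8 equiv), pyridine, 50 °C; KOH, MeOH, 0 °C to pH 8; Sephadex LH-20
Reagents that add atoms: sulfur trioxide–pyridine complex, [O-]S(=O)(=O)[n+]1ccccc1 (two SO3 units enter 24); potassium hydroxide, [K+].[OH-] (two potassium ions enter 24)
Why: O-Sulfation of phenolic and enolic hydroxyls with an amine–SO3 complex, the usual method for flavonoid sulfates; only O3 and O3' are free, and exchange to the potassium salt removes pyridinium, which would slow the hydrogenolysis.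

Step 15
Reactants: 24 dipotassium 5,7-bis(benzyloxy)-2-[4-(benzyloxy)-3-(sulfonatooxy)phenyl]-4-oxo-4H-chromen-3-yl sulfate
Product: 26 quercetin 3,3'-bissulfate (5,7-dihydroxy-2-[4-hydroxy-3-(sulfooxy)phenyl]-4-oxo-4H-chromen-3-yl hydrogen sulfate), via dipotassium quercetin 3,3'-bissulfate 25 (not isolated)
Conditions: H2 (1 atm), Pd/C (10%), MeOH/H2O, 25 °C; filter; 0.1 M HCl (2.0 equiv), 0 °C; C18 cartridge, freeze-dry
Reagents that add atoms: none
Why: Catalytic hydrogenolysis of aryl benzyl ethers under neutral conditions, known to leave aryl sulfate salts and the flavonol C2=C3 bond intact; cold stoichiometric acid and reversed-phase desalting then give the free acid form.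

## Compound list

1 | galactaric acid (meso) | OC(=O)[C@H](O)[C@@H](O)[C@@H](O)[C@H](O)C(=O)O | starting material
2 | potassium 3-(acetyloxy)-2-oxo-2H-pyran-6-carboxylate | CC(=O)Oc1ccc(C(=O)[O-])oc1=O.[K+] | intermediate
3 | 3-hydroxy-2-oxo-2H-pyran-6-carboxylic acid | O=C(O)c1ccc(O)c(=O)o1 | intermediate
4 | tert-butyl 3-hydroxy-2-oxo-2H-pyran-6-carboxylate | CC(C)(C)OC(=O)c1ccc(O)c(=O)o1 | intermediate
5 | benzyl bromide | BrCc1ccccc1 | starting material
6 | tert-butyl 3-(benzyloxy)-2-oxo-2H-pyran-6-carboxylate | CC(C)(C)OC(=O)c1ccc(OCc2ccccc2)c(=O)o1 | intermediate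
7 | 3-(benzyloxy)-2-oxo-2H-pyran-6-carboxylic acid | O=C(O)c1ccc(OCc2ccccc2)c(=O)o1 | intermediate
8 | 2,4,6-trihydroxyacetophenone | CC(=O)c1c(O)cc(O)cc1O | starting material
9 | 1-[2,4-bis(benzyloxy)-6-hydroxyphenyl]ethan-1-one | CC(=O)c1c(O)cc(OCc2ccccc2)cc1OCc1ccccc1 | intermediate
10 | {[1-(2,4-bis(benzyloxy)-6-[(trimethylsilyl)oxy]phenyl)ethenyl]oxy}trimethylsilane (not isolated, step 7) | C=C(O[Si](C)(C)C)c1c(O[Si](C)(C)C)cc(OCc2ccccc2)cc1OCc1ccccc1 | intermediate
11 | 1-{2,4-bis(benzyloxy)-6-[(trimethylsilyl)oxy]phenyl}-2-[(trimethylsilyl)oxy]ethan-1-one (not isolated, step 7) | C[Si](C)(C)OCC(=O)c1c(O[Si](C)(C)C)cc(OCc2ccccc2)cc1OCc1ccccc1 | intermediate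
12 | 1-[2,4-bis(benzyloxy)-6-hydroxyphenyl]-2-hydroxyethan-1-one | OCC(=O)c1c(O)cc(OCc2ccccc2)cc1OCc1ccccc1 | intermediate
13 | 1-[2,4-bis(benzyloxy)-6-hydroxyphenyl]-2-[(triisopropylsilyl)oxy]ethan-1-one | CC(C)[Si](C(C)C)(C(C)C)OCC(=O)c1c(O)cc(OCc2ccccc2)cc1OCc1ccccc1 | intermediate
14 | 3-(benzyloxy)-2-oxo-2H-pyran-6-carbonyl chloride (not isolated, step 9) | O=C(Cl)c1ccc(OCc2ccccc2)c(=O)o1 | intermediate
15 | 1-[2,4-bis(benzyloxy)-6-hydroxyphenyl]-3-[3-(benzyloxy)-2-oxo-2H-pyran-6-yl]-2-[(triisopropylsilyl)oxy]propane-1,3-dione (racemic; enolisable) | O=C(c1c(O)cc(OCc2ccccc2)cc1OCc1ccccc1)C(O[Si](C(C)C)(C(C)C)C(C)C)C(=O)c1ccc(OCc2ccccc2)c(=O)o1 | intermediate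
16 | 5,7-bis(benzyloxy)-2-[3-(benzyloxy)-2-oxo-2H-pyran-6-yl]-3-[(triisopropylsilyl)oxy]-4H-chromen-4-one | O=c1c(O[Si](C(C)C)(C(C)C)C(C)C)c(-c2ccc(OCc3ccccc3)c(=O)o2)oc2cc(OCc3ccccc3)cc(OCc3ccccc3)c12 | intermediate
17 | acetylene | C#C | starting material
18 | lithium acetylide (not isolated, step 11) | [Li]C#C | intermediate
19 | lithium ethynolate (not isolated, step 11) | C#C[O-].[Li+] | intermediate
20 | (triisopropylsilyloxy)ethyne | C#CO[Si](C(C)C)(C(C)C)C(C)C | intermediate
21 | 4-(benzyloxy)-1-{5,7-bis(benzyloxy)-4-oxo-3-[(triisopropylsilyl)oxy]-4H-chromen-2-yl}-5-[(triisopropylsilyl)oxy]-2-oxabicyclo[2.2.2]octa-5,7-dien-3-one (racemic, one enantiomer drawn; the bridgeheads are tied to each other by the bicycle; not isolated, step 12) | O=C1O[C@@]2(c3oc4cc(OCc5ccccc5)cc(OCc5ccccc5)c4c(=O)c3O[Si](C(C)C)(C(C)C)C(C)C)C=C[C@]1(OCc6ccccc6)C(O[Si](C(C)C)(C(C)C)C(C)C)=C2 | intermediate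
22 | 5,7-bis(benzyloxy)-2-{4-(benzyloxy)-3-[(triisopropylsilyl)oxy]phenyl}-3-[(triisopropylsilyl)oxy]-4H-chromen-4-one | O=c1c(O[Si](C(C)C)(C(C)C)C(C)C)c(-c2ccc(OCc3ccccc3)c(O[Si](C(C)C)(C(C)C)C(C)C)c2)oc2cc(OCc3ccccc3)cc(OCc3ccccc3)c12 | intermediate
23 | 5,7-bis(benzyloxy)-2-[4-(benzyloxy)-3-hydroxyphenyl]-3-hydroxy-4H-chromen-4-one | O=c1c(O)c(-c2ccc(OCc3ccccc3)c(O)c2)oc2cc(OCc3ccccc3)cc(OCc3ccccc3)c12 | intermediate
24 | dipotassium 5,7-bis(benzyloxy)-2-[4-(benzyloxy)-3-(sulfonatooxy)phenyl]-4-oxo-4H-chromen-3-yl sulfate | O=c1c(OS(=O)(=O)[O-])c(-c2ccc(OCc3ccccc3)c(OS(=O)(=O)[O-])c2)oc2cc(OCc3ccccc3)cc(OCc3ccccc3)c12.[K+].[K+] | intermediate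
25 | dipotassium 5,7-dihydroxy-2-[4-hydroxy-3-(sulfonatooxy)phenyl]-4-oxo-4H-chromen-3-yl sulfate (not isolated, step 15) | O=c1c(OS(=O)(=O)[O-])c(-c2ccc(O)c(OS(=O)(=O)[O-])c2)oc2cc(O)cc(O)c12.[K+].[K+] | intermediate
26 | quercetin 3,3'-bissulfate (5,7-dihydroxy-2-[4-hydroxy-3-(sulfooxy)phenyl]-4-oxo-4H-chromen-3-yl hydrogen sulfate) | O=c1c(OS(=O)(=O)O)c(-c2ccc(O)c(OS(=O)(=O)O)c2)oc2cc(O)cc(O)c12 | target

## Step count and risks

Total step count: 15. Longest linear sequence: 11 steps (steps 1–5, 9, 10, 12–15).

**Step 12 (key step).**
- Risk: the cycloaddition may be slow, because the 3-benzyloxy group raises the pyrone LUMO. During the long heating the ynol ether may isomerise to the silylketene or oligomerise before it adds. Some addition in the reverse orientation would put the silyloxy group next to ring C.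
- Fallback: ring B is brought in ready-made, setting out from 13. Commercial 4-(benzyloxy)-3-hydroxybenzaldehyde is silylated (i-Pr3SiCl, imidazole) to 4-(benzyloxy)-3-[(triisopropylsilyl)oxy]benzaldehyde F1. This is oxidised (NaClO2, NaH2PO4, 2-methyl-2-butene, Pinnick oxidation) to 4-(benzyloxy)-3-[(triisopropylsilyl)oxy]benzoic acid F2 and converted with oxalyl chloride into 4-(benzyloxy)-3-[(triisopropylsilyl)oxy]benzoyl chloride F3. The dianion of 13 (LiN(SiMe3)2) is acylated with F3 to give 1-[2,4-bis(benzyloxy)-6-hydroxyphenyl]-3-{4-(benzyloxy)-3-[(triisopropylsilyl)oxy]phenyl}-2-[(triisopropylsilyl)oxy]propane-1,3-dione F4. Cyclodehydration as in step 10 comes back to the route at 22.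

**Step 11.**
- Risk: the monolithium acetylide may disproportionate to the insoluble dilithium compound on warming. The ynolate may be deprotonated a second time. Silylation may occur on carbon and give the silylketene. The volatile product may be lost on isolation.
- Fallback: the alkyne is replaced by a ketene acetal, setting out from 16. Commercial tert-butyldimethylsilyl acetate is converted (LiN(i-Pr)2, t-BuMe2SiCl) into 1,1-bis[(tert-butyldimethylsilyl)oxy]ethene F5. Heating F5 with 16 should give, after cycloaddition, loss of CO2 and elimination of silanol, 5,7-bis(benzyloxy)-2-{4-(benzyloxy)-3-[(tert-butyldimethylsilyl)oxy]phenyl}-3-[(triisopropylsilyl)oxy]-4H-chromen-4-one F6. Buffered Bu4NF as in step 13 takes F6 back to the route at 23.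

**Step 9.**
- Risk: the amide base or the enolate may attack the pyrone ring. O-acylation may occur without the following acyl shift. The hindered silyloxy-bearing enolate carbon may acylate poorly.
- Fallback: the two events are separated, setting out from 13 and 14. The phenol is esterified (pyridine, DMAP, CH2Cl2) to 3,5-bis(benzyloxy)-2-{[(triisopropylsilyl)oxy]acetyl}phenyl 3-(benzyloxy)-2-oxo-2H-pyran-6-carboxylate F7. This is purified and then rearranged by a Baker–Venkataraman acyl shift (LiN(SiMe3)2, THF, −78 → 0 °C), coming back at 15.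

**Step 10.**
- Risk: the silyl ether may be lost under the acid. Dehydration of the hemiketal may be incomplete, because the electron-poor pyronyl group destabilises the oxocarbenium ion.
- Fallback: the silyl group is deliberately given up and put back, setting out from 15. Hot AcOH with catalytic H2SO4 should give 5,7-bis(benzyloxy)-2-[3-(benzyloxy)-2-oxo-2H-pyran-6-yl]-3-hydroxy-4H-chromen-4-one F8. Silylation of F8 (i-Pr3SiOTf, 2,6-lutidine) comes back at 16.

**Step 14.**
- Risk: sulfation of the hydrogen-bonded, less nucleophilic O3 may be incomplete. Sulfate may be lost by hydrolysis while the salt is isolated.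
- Fallback: protected sulfate diesters that can be chromatographed are used, setting out from 23. 2,2,2-Trichloroethyl chlorosulfate (Et3N, DMAP, THF) should give 5,7-bis(benzyloxy)-2-{4-(benzyloxy)-3-[(2,2,2-trichloroethoxy)sulfonyloxy]phenyl}-4-oxo-4H-chromen-3-yl 2,2,2-trichloroethyl sulfate F9. Reductive removal of the trichloroethyl groups (Zn, HCO2NH4, MeOH) and exchange to the potassium salt (KOH) comes back at 24.

## Further compounds

F1 | step 12 | 4-(benzyloxy)-3-[(triisopropylsilyl)oxy]benzaldehyde | O=Cc1ccc(OCc2ccccc2)c(O[Si](C(C)C)(C(C)C)C(C)C)c1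
F2 | step 12 | 4-(benzyloxy)-3-[(triisopropylsilyl)oxy]benzoic acid | O=C(O)c1ccc(OCc2ccccc2)c(O[Si](C(C)C)(C(C)C)C(C)C)c1
F3 | step 12 | 4-(benzyloxy)-3-[(triisopropylsilyl)oxy]benzoyl chloride | O=C(Cl)c1ccc(OCc2ccccc2)c(O[Si](C(C)C)(C(C)C)C(C)C)c1
F4 | step 12 | 1-[2,4-bis(benzyloxy)-6-hydroxyphenyl]-3-{4-(benzyloxy)-3-[(triisopropylsilyl)oxy]phenyl}-2-[(triisopropylsilyl)oxy]propane-1,3-dione (racemic) | O=C(c1c(O)cc(OCc2ccccc2)cc1OCc1ccccc1)C(O[Si](C(C)C)(C(C)C)C(C)C)C(=O)c1ccc(OCc2ccccc2)c(O[Si](C(C)C)(C(C)C)C(C)C)c1
F5 | step 11 | 1,1-bis[(tert-butyldimethylsilyl)oxy]ethene | C=C(O[Si](C)(C)C(C)(C)C)O[Si](C)(C)C(C)(C)C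
F6 | step 11 | 5,7-bis(benzyloxy)-2-{4-(benzyloxy)-3-[(tert-butyldimethylsilyl)oxy]phenyl}-3-[(triisopropylsilyl)oxy]-4H-chromen-4-one | O=c1c(O[Si](C(C)C)(C(C)C)C(C)C)c(-c2ccc(OCc3ccccc3)c(O[Si](C)(C)C(C)(C)C)c2)oc2cc(OCc3ccccc3)cc(OCc3ccccc3)c12
F7 | step 9 | 3,5-bis(benzyloxy)-2-{[(triisopropylsilyl)oxy]acetyl}phenyl 3-(benzyloxy)-2-oxo-2H-pyran-6-carboxylate | O=C(Oc1cc(OCc2ccccc2)cc(OCc2ccccc2)c1C(=O)CO[Si](C(C)C)(C(C)C)C(C)C)c1ccc(OCc2ccccc2)c(=O)o1
F8 | step 10 | 5,7-bis(benzyloxy)-2-[3-(benzyloxy)-2-oxo-2H-pyran-6-yl]-3-hydroxy-4H-chromen-4-one | O=c1c(O)c(-c2ccc(OCc3ccccc3)c(=O)o2)oc2cc(OCc3ccccc3)cc(OCc3ccccc3)c12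
F9 | step 14 | 5,7-bis(benzyloxy)-2-{4-(benzyloxy)-3-[(2,2,2-trichloroethoxy)sulfonyloxy]phenyl}-4-oxo-4H-chromen-3-yl 2,2,2-trichloroethyl sulfate | O=c1c(OS(=O)(=O)OCC(Cl)(Cl)Cl)c(-c2ccc(OCc3ccccc3)c(OS(=O)(=O)OCC(Cl)(Cl)Cl)c2)oc2cc(OCc3ccccc3)cc(OCc3ccccc3)c12
A1 | alternative 1 | 3-[3-(allyloxy)-4-(benzyloxy)phenyl]-3-[3,5-bis(benzyloxy)phenoxy]-2-hydroxypropanoic acid (racemic, the diastereomer that leads to the trans chromanone; one enantiomer drawn) | c1(ccc(OCc2ccccc2)c(OCC=C)c1)[C@@H](Oc1cc(OCc2ccccc2)cc(OCc2ccccc2)c1)[C@H](C(=O)O)O
A2 | alternative 1 | rac-(2R,3R)-2-[3-(allyloxy)-4-(benzyloxy)phenyl]-5,7-bis(benzyloxy)-3-hydroxychroman-4-one (trans, one enantiomer drawn) | c1(ccc(OCc2ccccc2)c(OCC=C)c1)[C@@H]1[C@H](C(=O)c2c(OCc3ccccc3)cc(OCc3ccccc3)cc2O1)O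
A3 | alternative 2 | phloroglucinol | Oc1cc(O)cc(O)c1
A4 | alternative 2 | ethyl 3-{4-(benzyloxy)-3-[(triisopropylsilyl)oxy]phenyl}-3-oxo-2-[(triisopropylsilyl)oxy]propanoate (racemic) | CCOC(=O)C(O[Si](C(C)C)(C(C)C)C(C)C)C(=O)c1ccc(OCc2ccccc2)c(O[Si](C(C)C)(C(C)C)C(C)C)c1
A5 | alternative 2 | 2-[4-(benzyloxy)-3-(triisopropylsilyloxy)phenyl]-5,7-dihydroxy-3-(triisopropylsilyloxy)-4H-chromen-4-one | O=c1c(O[Si](C(C)C)(C(C)C)C(C)C)c(-c2ccc(OCc3ccccc3)c(O[Si](C(C)C)(C(C)C)C(C)C)c2)oc2cc(O)cc(O)c12
A6 | alternative 3 | 2-iodo-1,3,5-tris(benzyloxy)benzene | Ic1c(OCc2ccccc2)cc(OCc2ccccc2)cc1OCc1ccccc1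
A7 | alternative 3 | 1-[4-(benzyloxy)-3-(methoxymethoxy)phenyl]-2-(methoxymethoxy)ethan-1-one | COCOCC(=O)c1ccc(OCc2ccccc2)c(OCOC)c1
A8 | alternative 3 | 1-[4-(benzyloxy)-3-(methoxymethoxy)phenyl]-2-(methoxymethoxy)-3-[2,4,6-tris(benzyloxy)phenyl]propane-1,3-dione (racemic, enolisable) | O=C(c1c(OCc2ccccc2)cc(OCc2ccccc2)cc1OCc1ccccc1)C(OCOC)C(=O)c1ccc(OCc2ccccc2)c(OCOC)c1
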